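## The problem

Compound 22 is a 2-methyl-6-alkylbenzene-1,4-diol. Its C20 side chain runs from the benzylic methylene C1' to the terminal CH2OH at C16' and carries four trisubstituted E alkenes (C2'=C3', C6'=C7', C10'=C11', C14'=C15'), a primary allylic alcohol at C16' and one stereocentre, the (S)-configured secondary allylic alcohol at C5'. No ring has to be closed, so the task is chain assembly with full E control. The lone stereocentre has no neighbour that could direct it and must come from a reagent, a catalyst or an enzyme. The free hydroquinone oxidises in air to the quinone and, under acid, adds through its ortho hydroxyl to the C2'=C3' alkene to give a chroman. The C5' carbinol is allylic and can ionise or transpose under acid, and the 1,5-diene array cyclises with strong Lewis or Brønsted acids. The phenols therefore have to be unmasked late and without acid. The feature that invites the chosen key step is that C5' is an ordinary allylic methylene next to the C6'=C7' alkene. Without its oxygen, the molecule is the 16'-hydroxylated geranylgeranyl methylhydroquinone 21, and C5' is the carbon that carries the hydroxyl group in farnesol. All the difficulty then sits in one C–H to C–OH exchange, which must pick one of about ten allylic sites and one of two enantiotopic hydrogens, a demand that only an enzyme active site can be expected to meet.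

## Retrosynthesis

**C5'–O (22 to 21).** The C5'–O bond is cut, leaving the 5'-deoxy compound 21. The neighbouring cuts, C4'–C5' or C5'–C6' with a chiral reagent, break the chain in its middle and oblige a secondary allylic oxygen to travel through organometallic coupling and oxidative unmasking. Cutting C–O instead leaves an achiral all-E chain whose C5'–C16' part is the farnesol skeleton. The forward reaction, a cytochrome P450 hydroxylation, must find C5', remove the pro-S hydrogen, hydroxylate and not epoxidise, and tolerate the hydroquinone.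

**Unmasking (21 to 20 to 19 to 18).** No skeletal bond is cut. The hydroquinone is traced to quinone 20 (reduction with Na2S2O4), 20 to the dimethyl ether 19 (oxidative demethylation) and 19 to its C16' silyl ether 18. Methyl ethers survive organolithium, Al(CH3)3 and nickel chemistry and are removed at 0 °C without the acid that would close a chroman. The silyl ether is removed first so that fluoride never meets a quinone.

**C1'–C2' and C3'–CH3 (18 to 11 and 16, through 17).** These two bonds are cut together. The alternatives at this site are an aryl-metal attack on an allylic halide (SN2 against SN2' and E/Z erosion) or Friedel–Crafts prenylation (ring regioisomers and chromans). Carboalumination of the terminal alkyne 11 builds the E C2'=C3' alkene with its methyl group from Al(CH3)3, and the same alkenylalane 17 couples with benzyl chloride 16. The precursors are a C14 enyne and a C9 arene.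

**C4'–C5' (11 to 10 to 7 and 8, through 9).** The three carbons C2'–C4' come from 1-(trimethylsilyl)propyne 8, lithiated to 9, and C5'–C16' from the allylic bromide 7. The silyl group steers alkylation to the propargylic carbon and is then removed from 10 to give 11. The forward step asks only for SN2 substitution at a primary allylic bromide.

**C16'–O and the C5' leaving group (7 to 6 to 5 to 4 to 3 to 2 to 1).** The C16' oxygen is traced to an E-selective allylic oxidation of farnesyl acetate 2, made from farnesol 1. Three of the four alkenes are bought with 1 and the fourth (C14'=C15') keeps its geometry in the oxidation. Silylation (4), acetate removal (5) and mesylate 6 to bromide 7 exchange the protecting pattern. The farnesol oxygen on the future C5' is given up here and returned by the enzyme at the end.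

**C(aryl)–C1' (16 to 15 to 14 to 13 to 12).** The benzylic carbon is introduced by ortho-formylation of 4-methoxy-2-methylphenol 12, whose only free ortho position is the required one. O-Methylation (14), reduction (15) and chlorination (16) follow.

## Roads not taken

Alternative 1: The cut is C8'–C9' with creation of the E C6'=C7' alkene by a Johnson–Claisen rearrangement. The C6'-epimeric isopropenyl carbinol A1, which already holds the arene, C1'–C8' and the (S)-C5' silyl ether, would react with triethyl orthoacetate and acid to give the ester A2. Its merits are that both epimers converge because C6' becomes sp2, that a chair transition state with the C5' branch equatorial gives the E alkene, and that every step is known. Its weak points are three. The (S)-C5' centre still has to be made by another asymmetric reaction, so the stereochemical problem is moved and not solved. A2 ends at C10', so C11'–C16' with two more E trisubstituted alkenes and the C16' alcohol need several further steps, and the alkenes that farnesol offers ready-made are not used. Hot acid also meets an allylic silyl ether beside an electron-rich arene. On certainty this road is clearly better than a route that depends on an enzyme not yet identified. The chosen plan sets against it an intact C15 building block, a shorter and more convergent assembly, and a stereocentre made in a single operation.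

Alternative 2: The cuts are C1'–C2' and C3'–CH3, as in step 12 of the chosen route, but with the (S)-C5' oxygen already in place. Alcohol 5 would be oxidised to the enal A3, propargylated enantioselectively and silylated to the alkyne A4. Carboalumination and Pd(PPh3)4- or nickel-catalysed coupling with 16 would then give the fully protected target A5. Its merits are that every step is precedented, that farnesol's own oxygen becomes the C5' oxygen, and that the route from 5 to 22 is one step shorter than the chosen one. Its weak points are three. The enantioselectivity of propargylation of a β,β-disubstituted enal need not be complete, and an oily product with one stereocentre offers no upgrade. The C5' silyl ether is allylic with a trisubstituted alkene and can ionise under Al(CH3)3/Cp2ZrCl2, and the homopropargylic oxygen can chelate and disturb the regiochemistry of carboalumination. The secondary allylic alcohol must pass the oxidation with tetravalent cerium. In certainty and length this road is as good as or better than the chosen plan. The chosen plan sets against it the prospect of complete enantiocontrol, a stereocentre never exposed to Lewis acid or oxidant, and compound 21 as a general substrate for other hydroxylated congeners. Both roads share steps 1–4 and 8–11, so this one is kept as the fallback for step 16.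

Alternative 3: The cut is C4'–C5' with cleavage of C2'–O in a [2,3]-Wittig rearrangement. The (R)-carbinol A6 would be etherified with bromide 7 to the bis-allyl ether A7. n-Butyllithium would deprotonate C5', and the shift would form C4'–C5' and the C2'=C3' alkene to give A8. Its merits are that it joins two fragments, forms a C–C bond and transfers chirality from C2' to C5' in one step. An envelope transition state with CH2Ar pseudo-equatorial and the alkenyl group exo correlates (R)-C2' with (S)-C5'. Its weak points are the several selectivities required at once. The base can also remove the C2' hydrogen, the benzylic C1' hydrogens or a ring hydrogen ortho to OCH3. The [1,2] shift competes. The E/Z ratio of a trisubstituted alkene formed from a 2-methylallyl unit is uncertain. Since C4' is an unsubstituted terminus, the C5' configuration depends only on the exo placement of the alkenyl group. A6 also needs its own asymmetric synthesis. Compared with the chosen plan this road is known chemistry and builds the skeleton convergently, which counts in its favour. The chosen plan replaces these chemical selectivities by one enzymatic one and keeps all alkene geometries fixed from reliable reactions.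

Key step: step 16

Assumption: the cytochrome P450 variant of step 16 is not yet known and is taken to be found by screening and directed evolution of CYP102A1 libraries; all material is the all-E isomer of the target SMILES.

## Route

Step 1
Reactants: 1 (2E,6E)-farnesol
Product: 2 (2E,6E)-farnesyl acetate
Conditions: Ac2O, pyridine, 4-(dimethylamino)pyridine (cat.), CH2Cl2, 0 °C to rt
Reagents that add atoms: acetic anhydride, CC(=O)OC(C)=O
Why: Acylation of a primary allylic alcohol under nucleophilic catalysis; the acetate masks the future C5' oxygen and deactivates the adjacent alkene toward the oxidation of step 2.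

Step 2
Reactants: 2 (2E,6E)-farnesyl acetate
Product: 3 (2E,6E,10E)-12-hydroxy-3,7,11-trimethyldodeca-2,6,10-trien-1-yl acetate
Conditions: SeO2 (cat.), t-BuOOH, salicylic acid (cat.), CH2Cl2, 0 °C to rt, stopped at partial conversion
Reagents that add atoms: tert-butyl hydroperoxide, CC(C)(C)OO; selenium dioxide (oxygen carrier), O=[Se]=O
Why: Riley allylic oxidation, catalytic in selenium: ene reaction at the terminal, least hindered alkene and [2,3]-sigmatropic shift of the allylseleninic acid place oxygen on the E methyl group, so the E C14'=C15' geometry is fixed here; the acetate-bearing alkene is deactivated, and partial conversion limits further oxidation to the enal.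

Step 3
Reactants: 3 (2E,6E,10E)-12-hydroxy-3,7,11-trimethyldodeca-2,6,10-trien-1-yl acetate
Product: 4 (2E,6E,10E)-12-[(tert-butyldimethylsilyl)oxy]-3,7,11-trimethyldodeca-2,6,10-trien-1-yl acetate
Conditions: TBSCl, imidazole, DMF, rt
Reagents that add atoms: tert-butyldimethylsilyl chloride, CC(C)(C)[Si](C)(C)Cl
Why: Standard silylation of a primary alcohol; the silyl ether should withstand carbonate, organolithium and Al(CH3)3 in the steps that follow.

Step 4
Reactants: 4 (2E,6E,10E)-12-[(tert-butyldimethylsilyl)oxy]-3,7,11-trimethyldodeca-2,6,10-trien-1-yl acetate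
Product: 5 (2E,6E,10E)-12-[(tert-butyldimethylsilyl)oxy]-3,7,11-trimethyldodeca-2,6,10-trien-1-ol
Conditions: K2CO3 (cat.), MeOH, rt
Reagents that add atoms: none
Why: Base-catalysed transesterification removes the acetate; the hindered silyl ether is stable to methoxide at room temperature.

Step 5
Reactants: 5 (2E,6E,10E)-12-[(tert-butyldimethylsilyl)oxy]-3,7,11-trimethyldodeca-2,6,10-trien-1-ol
Product: 7 (2E,6E,10E)-1-bromo-12-[(tert-butyldimethylsilyl)oxy]-3,7,11-trimethyldodeca-2,6,10-triene, via allylic methanesulfonate 6 (not isolated)
Conditions: MsCl, Et3N, THF, −45 °C; then LiBr, THF, 0 °C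
Reagents that add atoms: lithium bromide, [Li+].[Br-]; methanesulfonyl chloride (in intermediate 6 only), CS(=O)(=O)Cl
Why: Mesylation followed by SN2 displacement with bromide at low temperature gives the primary allylic bromide without acid, allylic transposition or loss of E geometry.

Step 6
Reactants: 7 (2E,6E,10E)-1-bromo-12-[(tert-butyldimethylsilyl)oxy]-3,7,11-trimethyldodeca-2,6,10-triene; 8 1-(trimethylsilyl)propyne
Product: 10 (5E,9E,13E)-15-[(tert-butyldimethylsilyl)oxy]-6,10,14-trimethyl-1-(trimethylsilyl)pentadeca-5,9,13-trien-1-yne, via 3-lithio-1-(trimethylsilyl)propyne 9 (not isolated)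
Conditions: 8, n-BuLi, THF, −78 °C; then 7, −78 °C to rt
Reagents that add atoms: n-butyllithium (lithium of intermediate 9 only), [Li]CCCC
Why: Propargylic deprotonation gives an anion whose acetylenic end is blocked by silicon, so it alkylates at CH2 by SN2 attack on the primary allylic bromide and forms the C4'–C5' bond without allene formation.

Step 7
Reactants: 10 (5E,9E,13E)-15-[(tert-butyldimethylsilyl)oxy]-6,10,14-trimethyl-1-(trimethylsilyl)pentadeca-5,9,13-trien-1-yne
Product: 11 (5E,9E,13E)-15-[(tert-butyldimethylsilyl)oxy]-6,10,14-trimethylpentadeca-5,9,13-trien-1-yne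
Conditions: K2CO3 (cat.), MeOH/THF, rt
Reagents that add atoms: none
Why: Methoxide cleaves the C(sp)–Si bond selectively (protodesilylation of an alkynylsilane); the O–Si bond of the tert-butyldimethylsilyl ether is not attacked under these conditions.

Step 8
Reactants: 12 4-methoxy-2-methylphenol
Product: 13 2-hydroxy-5-methoxy-3-methylbenzaldehyde
Conditions: MgCl2, Et3N, (CH2O)n, MeCN, reflux
Reagents that add atoms: paraformaldehyde (as formaldehyde), C=O
Why: Casnati–Skattebøl ortho-formylation: the magnesium phenoxide delivers formaldehyde to the only free ortho position, and a second formaldehyde oxidises the magnesium benzyl alkoxide to the aldehyde by hydride transfer.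

Step 9
Reactants: 13 2-hydroxy-5-methoxy-3-methylbenzaldehyde
Product: 14 2,5-dimethoxy-3-methylbenzaldehyde
Conditions: MeI, K2CO3, DMF, rt
Reagents that add atoms: iodomethane, CI
Why: Williamson O-methylation of the phenoxide; no other acidic site is present.

Step 10
Reactants: 14 2,5-dimethoxy-3-methylbenzaldehyde
Product: 15 (2,5-dimethoxy-3-methylphenyl)methanol
Conditions: NaBH4, MeOH, 0 °C
Reagents that add atoms: none
Why: Hydride reduction of an aromatic aldehyde to the benzylic alcohol.

Step 11
Reactants: 15 (2,5-dimethoxy-3-methylphenyl)methanol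
Product: 16 1-(chloromethyl)-2,5-dimethoxy-3-methylbenzene
Conditions: SOCl2, CH2Cl2, 0 °C to rt
Reagents that add atoms: thionyl chloride, O=S(Cl)Cl
Why: Chlorination through the chlorosulfite; the electron-rich benzylic position is substituted readily, and the chloride is used promptly in step 12.

Step 12
Reactants: 11 (5E,9E,13E)-15-[(tert-butyldimethylsilyl)oxy]-6,10,14-trimethylpentadeca-5,9,13-trien-1-yne; 16 1-(chloromethyl)-2,5-dimethoxy-3-methylbenzene
Product: 18 tert-butyl{[(2E,6E,10E,14E)-16-(2,5-dimethoxy-3-methylphenyl)-2,6,10,14-tetramethylhexadeca-2,6,10,14-tetraen-1-yl]oxy}dimethylsilane, via alkenyldimethylalane 17 (not isolated)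
Conditions: Al(CH3)3, Cp2ZrCl2 (cat.), ClCH2CH2Cl, 0 °C to rt; volatiles removed; then 16, NiCl2(PPh3)2 (cat.)/n-BuLi, THF, rt
Reagents that add atoms: trimethylaluminium, C[Al](C)C
Why: Negishi carboalumination adds CH3 and Al syn across the terminal alkyne with aluminium on the terminal carbon, which fixes the E C2'=C3' alkene; zerovalent nickel, formed from the divalent nickel complex NiCl2(PPh3)2 and n-BuLi, then inserts into the benzylic C–Cl bond, accepts the alkenyl group from aluminium and forms C1'–C2' by reductive elimination with retention of geometry.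

Step 13
Reactants: 18 tert-butyl{[(2E,6E,10E,14E)-16-(2,5-dimethoxy-3-methylphenyl)-2,6,10,14-tetramethylhexadeca-2,6,10,14-tetraen-1-yl]oxy}dimethylsilane
Product: 19 (2E,6E,10E,14E)-16-(2,5-dimethoxy-3-methylphenyl)-2,6,10,14-tetramethylhexadeca-2,6,10,14-tetraen-1-ol
Conditions: TBAF, THF, 0 °C to rt
Reagents that add atoms: none
Why: Fluoride-induced desilylation driven by the Si–F bond; aryl methyl ethers and alkenes are inert.

Step 14
Reactants: 19 (2E,6E,10E,14E)-16-(2,5-dimethoxy-3-methylphenyl)-2,6,10,14-tetramethylhexadeca-2,6,10,14-tetraen-1-ol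
Product: 20 2-[(2E,6E,10E,14E)-16-hydroxy-3,7,11,15-tetramethylhexadeca-2,6,10,14-tetraen-1-yl]-6-methylcyclohexa-2,5-diene-1,4-dione
Conditions: (NH4)2Ce(NO3)6, MeCN/H2O, 0 °C, short reaction time
Reagents that add atoms: water, O
Why: Oxidative demethylation of a hydroquinone dimethyl ether by tetravalent cerium: two one-electron oxidations of the arene, addition of water at the two ipso carbons and loss of methanol give the para-quinone; the reaction is fast at 0 °C, so isolated alkenes and the allylic alcohol should be spared.

Step 15
Reactants: 20 2-[(2E,6E,10E,14E)-16-hydroxy-3,7,11,15-tetramethylhexadeca-2,6,10,14-tetraen-1-yl]-6-methylcyclohexa-2,5-diene-1,4-dione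
Product: 21 2-[(2E,6E,10E,14E)-16-hydroxy-3,7,11,15-tetramethylhexadeca-2,6,10,14-tetraen-1-yl]-6-methylbenzene-1,4-diol
Conditions: Na2S2O4, Et2O/H2O, rt, argon
Reagents that add atoms: none
Why: Two-electron reduction of the quinone by dithionite in a two-phase system, without acid or base, so that neither chroman formation nor alkene isomerisation can occur; the hydroquinone is kept under argon.

Step 16
Reactants: 21 2-[(2E,6E,10E,14E)-16-hydroxy-3,7,11,15-tetramethylhexadeca-2,6,10,14-tetraen-1-yl]-6-methylbenzene-1,4-diol
Product: 22 2-[(2E,5S,6E,10E,14E)-5,16-dihydroxy-3,7,11,15-tetramethylhexadeca-2,6,10,14-tetraen-1-yl]-6-methylbenzene-1,4-diol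
Conditions: CYP102A1 variant (cytochrome P450 monooxygenase, from screening), O2 (air), NADP+ (cat.), D-glucose, glucose dehydrogenase, catalase, sodium ascorbate, 2-hydroxypropyl-β-cyclodextrin, KH2PO4/K2HPO4 buffer pH 7.4, 25 °C; extraction and chromatography under argon
Reagents that add atoms: dioxygen, O=O
Why: Proposed new method: electrons from NADPH and O2 convert the heme iron of the enzyme into the ferryl-oxo porphyrin radical cation (tetravalent iron), which abstracts one hydrogen from the C5' methylene of 21, and the allylic radical is captured by the iron-bound hydroxyl on the same face before it can rotate or transpose to C7', so the C5'–O bond forms with retention. The closest known reaction type is allylic hydroxylation of acyclic terpenoids and prenyl chains by engineered CYP102A1 variants; hydroxylation at C5' of a prenylated hydroquinone has not been shown, which is why a variant has to be found by screening. No ring is formed and no skeletal bond changes. The (S) configuration is controlled by the enzyme alone: removal of the pro-S hydrogen with retention gives (S), and the substrate has no bias of its own. The step needs site selectivity for C5' over C1', C4', C8', C9', C12', C13' and the allylic methyl groups, hydroxylation in preference to epoxidation, and no further oxidation of the C16' alcohol. What the substrate contributes is the weak allylic C5'–H bond and two polar ends, the hydroquinone ring and the C16' hydroxyl, between which a binding channel can measure the chain and hold C5' over the iron. Glucose dehydrogenase regenerates NADPH at the expense of glucose (oxidised to gluconolactone), catalase and ascorbate suppress peroxide and quinone formation, and the cyclodextrin keeps the lipophilic substrate available.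

## Compound list

1 | (2E,6E)-farnesol | CC(C)=CCC/C(C)=C/CC/C(C)=C/CO | starting material
2 | (2E,6E)-farnesyl acetate | CC(C)=CCC/C(C)=C/CC/C(C)=C/COC(C)=O | intermediate
3 | (2E,6E,10E)-12-hydroxy-3,7,11-trimethyldodeca-2,6,10-trien-1-yl acetate | C/C(=C\CC/C(C)=C/CC/C(C)=C/COC(C)=O)CO | intermediate
4 | (2E,6E,10E)-12-[(tert-butyldimethylsilyl)oxy]-3,7,11-trimethyldodeca-2,6,10-trien-1-yl acetate | C/C(=C\CC/C(C)=C/CC/C(C)=C/COC(C)=O)CO[Si](C)(C)C(C)(C)C | intermediate
5 | (2E,6E,10E)-12-[(tert-butyldimethylsilyl)oxy]-3,7,11-trimethyldodeca-2,6,10-trien-1-ol | C/C(=C\CC/C(C)=C/CC/C(C)=C/CO)CO[Si](C)(C)C(C)(C)C | intermediate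
6 | (2E,6E,10E)-12-[(tert-butyldimethylsilyl)oxy]-3,7,11-trimethyldodeca-2,6,10-trien-1-yl methanesulfonate | C/C(=C\CC/C(C)=C/CC/C(C)=C/COS(C)(=O)=O)CO[Si](C)(C)C(C)(C)C | intermediate
7 | (2E,6E,10E)-1-bromo-12-[(tert-butyldimethylsilyl)oxy]-3,7,11-trimethyldodeca-2,6,10-triene | C/C(=C\CC/C(C)=C/CC/C(C)=C/CBr)CO[Si](C)(C)C(C)(C)C | intermediate
8 | 1-(trimethylsilyl)propyne | CC#C[Si](C)(C)C | starting material
9 | 3-lithio-1-(trimethylsilyl)propyne | [Li]CC#C[Si](C)(C)C | intermediate
10 | (5E,9E,13E)-15-[(tert-butyldimethylsilyl)oxy]-6,10,14-trimethyl-1-(trimethylsilyl)pentadeca-5,9,13-trien-1-yne | C/C(=C\CC/C(C)=C/CC/C(C)=C/CCC#C[Si](C)(C)C)CO[Si](C)(C)C(C)(C)C | intermediate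
11 | (5E,9E,13E)-15-[(tert-butyldimethylsilyl)oxy]-6,10,14-trimethylpentadeca-5,9,13-trien-1-yne | C/C(=C\CC/C(C)=C/CC/C(C)=C/CCC#C)CO[Si](C)(C)C(C)(C)C | intermediate
12 | 4-methoxy-2-methylphenol | COc1ccc(O)c(C)c1 | starting material
13 | 2-hydroxy-5-methoxy-3-methylbenzaldehyde | COc1cc(C)c(O)c(C=O)c1 | intermediate
14 | 2,5-dimethoxy-3-methylbenzaldehyde | COc1cc(C)c(OC)c(C=O)c1 | intermediate
15 | (2,5-dimethoxy-3-methylphenyl)methanol | COc1cc(C)c(OC)c(CO)c1 | intermediate
16 | 1-(chloromethyl)-2,5-dimethoxy-3-methylbenzene | COc1cc(C)c(OC)c(CCl)c1 | intermediate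
17 | [(1E,5E,9E,13E)-15-[(tert-butyldimethylsilyl)oxy]-2,6,10,14-tetramethylpentadeca-1,5,9,13-tetraen-1-yl]dimethylalane | C/C(=C\CC/C(C)=C/CC/C(C)=C/CC/C(C)=C/[Al](C)C)CO[Si](C)(C)C(C)(C)C | intermediate
18 | tert-butyl{[(2E,6E,10E,14E)-16-(2,5-dimethoxy-3-methylphenyl)-2,6,10,14-tetramethylhexadeca-2,6,10,14-tetraen-1-yl]oxy}dimethylsilane | C/C(=C\CC/C(C)=C/CC/C(C)=C/CC/C(C)=C/Cc1cc(OC)cc(C)c1OC)CO[Si](C)(C)C(C)(C)C | intermediate
19 | (2E,6E,10E,14E)-16-(2,5-dimethoxy-3-methylphenyl)-2,6,10,14-tetramethylhexadeca-2,6,10,14-tetraen-1-ol | C/C(=C\CC/C(C)=C/CC/C(C)=C/CC/C(C)=C/Cc1cc(OC)cc(C)c1OC)CO | intermediate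
20 | 2-[(2E,6E,10E,14E)-16-hydroxy-3,7,11,15-tetramethylhexadeca-2,6,10,14-tetraen-1-yl]-6-methylcyclohexa-2,5-diene-1,4-dione | C/C(=C\CC/C(C)=C/CC/C(C)=C/CC/C(C)=C/CC1=CC(=O)C=C(C)C1=O)CO | intermediate
21 | 2-[(2E,6E,10E,14E)-16-hydroxy-3,7,11,15-tetramethylhexadeca-2,6,10,14-tetraen-1-yl]-6-methylbenzene-1,4-diol | C/C(=C\CC/C(C)=C/CC/C(C)=C/CC/C(C)=C/Cc1cc(O)cc(C)c1O)CO | intermediate
22 | 2-[(2E,5S,6E,10E,14E)-5,16-dihydroxy-3,7,11,15-tetramethylhexadeca-2,6,10,14-tetraen-1-yl]-6-methylbenzene-1,4-diol | C/C(=C\CC/C(C)=C/CC/C(C)=C/[C@@H](O)C/C(C)=C/Cc1cc(O)cc(C)c1O)CO | target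

## Step count and risks

Total step count: 16. Longest linear sequence: 12 steps (steps 1–7 and 12–16, from 1). The arene branch (steps 8–11) has 4 steps.

**Step 16 (key step, proposed new method).**
- What may go wrong: hydrogen abstraction at another allylic site, oxygen transfer to an alkene in place of a C–H bond, poor discrimination between the two C5' hydrogens, further oxidation at C16', and autoxidation of the hydroquinone with uncoupled NADPH consumption. All of these rest on substrate binding, which cannot be predicted for an enzyme not yet identified.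
- Fallback by known chemistry, setting out from 5 (and using 16) and returning at 22:
  - MnO2 in CH2Cl2 oxidises 5 to (2E,6E,10E)-12-[(tert-butyldimethylsilyl)oxy]-3,7,11-trimethyldodeca-2,6,10-trienal F1.
  - Enantioselective propargylation of F1 with allenylboronic acid pinacol ester under a chiral BINOL-derived phosphoric acid, the catalyst enantiomer chosen for addition to the Si face of the aldehyde, gives (4S,5E,9E,13E)-15-[(tert-butyldimethylsilyl)oxy]-6,10,14-trimethylpentadeca-5,9,13-trien-1-yn-4-ol F2.
  - TBSOTf and 2,6-lutidine give the (S)-4,15-bis(silyl ether) of that enynol F3, which is the alkyne A4 of Alternative 2.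
  - Al(CH3)3/Cp2ZrCl2 carboalumination gives the (S)-5-silyloxy alkenyldimethylalane F4, and NiCl2(PPh3)2-catalysed coupling with 16 gives the 5',16'-bis(silyl ether) of the target dimethyl ether F5, identical with A5.
  - TBAF gives (2E,6E,10E,12S,14E)-16-(2,5-dimethoxy-3-methylphenyl)-2,6,10,14-tetramethylhexadeca-2,6,10,14-tetraene-1,12-diol F6.
  - (NH4)2Ce(NO3)6 gives the quinone 2-[(2E,5S,6E,10E,14E)-5,16-dihydroxy-3,7,11,15-tetramethylhexadeca-2,6,10,14-tetraen-1-yl]-6-methylcyclohexa-2,5-diene-1,4-dione F7, and Na2S2O4 reduces it to 22.
- This sequence also supplies the authentic reference sample against which an enzyme screen would be read. If only the free hydroquinone were the obstacle, the same screen could be run on 19, whose C5' hydroxylation product would be F6.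

**Step 2.**
- What may go wrong: further oxidation of the new alcohol to the enal, competing oxidation at internal allylic positions, and low conversion, because the selenium reagent distinguishes the three alkenes only by substitution and by the inductive effect of the acetate.
- Fallback from 2, returning at 3:
  - NBS in aqueous THF converts the terminal alkene into the bromohydrin (2E,6E)-10-bromo-11-hydroxy-3,7,11-trimethyldodeca-2,6-dien-1-yl acetate F8.
  - DBU closes it to the epoxide (2E,6E)-9-(3,3-dimethyloxiran-2-yl)-3,7-dimethylnona-2,6-dien-1-yl acetate F9.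
  - HIO4 cleaves F9 to (2E,6E)-3,7-dimethyl-10-oxodeca-2,6-dien-1-yl acetate F10.
  - E-selective Wittig olefination with 2-(triphenylphosphoranylidene)propanal gives (2E,6E,10E)-3,7,11-trimethyl-12-oxododeca-2,6,10-trien-1-yl acetate F11, and NaBH4 at 0 °C reduces the aldehyde to 3.

**Step 12.**
- What may go wrong: reductive homocoupling of the electron-rich benzyl chloride and protodealumination may outpace transfer of the alkenyl group from aluminium to nickel, and a minor regioisomeric carboalumination would carry through.
- Fallback from 11 and 16, returning at 18: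
  - The alkenylalane 17 is quenched with I2 to the isolable tert-butyl{[(2E,6E,10E,14E)-15-iodo-2,6,10,14-tetramethylpentadeca-2,6,10,14-tetraen-1-yl]oxy}dimethylsilane F12, which can be purified from regioisomer.
  - 16 is converted with Zn and LiCl in THF into (2,5-dimethoxy-3-methylbenzyl)zinc chloride F13.
  - Pd(PPh3)4-catalysed Negishi coupling of F12 with F13, with the roles of the partners reversed, gives 18.

**Step 14.**
- What may go wrong: oxidation by tetravalent cerium may extend to the trisubstituted alkenes or the allylic alcohol, and the nitric acid set free may promote cyclisation of the polyene, because the substrate must stay in the medium until both methyl groups are lost.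
- Fallback from 16 and 17, returning at 20, in which the oxidation is moved to the simple arene:
  - (NH4)2Ce(NO3)6 converts 16 into 2-(chloromethyl)-6-methylcyclohexa-2,5-diene-1,4-dione F14.
  - Nickel-catalysed coupling of 17 with F14 gives the C16' tert-butyldimethylsilyl ether of quinone 20 F15.
  - HF·pyridine in THF gives 20.
- The price is an unsubstituted quinone position exposed to the organoaluminium reagent.

## Further compounds

F1 | step 16 | (2E,6E,10E)-12-[(tert-butyldimethylsilyl)oxy]-3,7,11-trimethyldodeca-2,6,10-trienal | C/C(=C\CC/C(C)=C/CC/C(C)=C/C=O)CO[Si](C)(C)C(C)(C)C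
F2 | step 16 | (4S,5E,9E,13E)-15-[(tert-butyldimethylsilyl)oxy]-6,10,14-trimethylpentadeca-5,9,13-trien-1-yn-4-ol | C/C(=C\CC/C(C)=C/CC/C(C)=C/[C@@H](O)CC#C)CO[Si](C)(C)C(C)(C)C
F3 | step 16 | (4S,5E,9E,13E)-4,15-bis[(tert-butyldimethylsilyl)oxy]-6,10,14-trimethylpentadeca-5,9,13-trien-1-yne | C/C(=C\CC/C(C)=C/CC/C(C)=C/[C@@H](O[Si](C)(C)C(C)(C)C)CC#C)CO[Si](C)(C)C(C)(C)C
F4 | step 16 | [(1E,4S,5E,9E,13E)-4,15-bis[(tert-butyldimethylsilyl)oxy]-2,6,10,14-tetramethylpentadeca-1,5,9,13-tetraen-1-yl]dimethylalane | C/C(=C\CC/C(C)=C/CC/C(C)=C/[C@@H](O[Si](C)(C)C(C)(C)C)C/C(C)=C/[Al](C)C)CO[Si](C)(C)C(C)(C)C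
F5 | step 16 | 5',16'-bis(tert-butyldimethylsilyl) ether of the (5'S) target dimethyl ether | C/C(=C\CC/C(C)=C/CC/C(C)=C/[C@@H](O[Si](C)(C)C(C)(C)C)C/C(C)=C/Cc1cc(OC)cc(C)c1OC)CO[Si](C)(C)C(C)(C)C
F6 | step 16 | (2E,6E,10E,12S,14E)-16-(2,5-dimethoxy-3-methylphenyl)-2,6,10,14-tetramethylhexadeca-2,6,10,14-tetraene-1,12-diol | C/C(=C\CC/C(C)=C/CC/C(C)=C/[C@@H](O)C/C(C)=C/Cc1cc(OC)cc(C)c1OC)CO
F7 | step 16 | 2-[(2E,5S,6E,10E,14E)-5,16-dihydroxy-3,7,11,15-tetramethylhexadeca-2,6,10,14-tetraen-1-yl]-6-methylcyclohexa-2,5-diene-1,4-dione | C/C(=C\CC/C(C)=C/CC/C(C)=C/[C@@H](O)C/C(C)=C/CC1=CC(=O)C=C(C)C1=O)CO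
F8 | step 2 | (2E,6E)-10-bromo-11-hydroxy-3,7,11-trimethyldodeca-2,6-dien-1-yl acetate (racemic) | CC(C)(O)C(Br)CC/C(C)=C/CC/C(C)=C/COC(C)=O
F9 | step 2 | (2E,6E)-9-(3,3-dimethyloxiran-2-yl)-3,7-dimethylnona-2,6-dien-1-yl acetate (racemic) | CC1(C)OC1CC/C(C)=C/CC/C(C)=C/COC(C)=O
F10 | step 2 | (2E,6E)-3,7-dimethyl-10-oxodeca-2,6-dien-1-yl acetate | O=CCC/C(C)=C/CC/C(C)=C/COC(C)=O
F11 | step 2 | (2E,6E,10E)-3,7,11-trimethyl-12-oxododeca-2,6,10-trien-1-yl acetate | C/C(C=O)=C\CC/C(C)=C/CC/C(C)=C/COC(C)=O
F12 | step 12 | tert-butyl{[(2E,6E,10E,14E)-15-iodo-2,6,10,14-tetramethylpentadeca-2,6,10,14-tetraen-1-yl]oxy}dimethylsilane | C/C(=C\CC/C(C)=C/CC/C(C)=C/CC/C(C)=C/I)CO[Si](C)(C)C(C)(C)C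
F13 | step 12 | (2,5-dimethoxy-3-methylbenzyl)zinc chloride | COc1cc(C)c(OC)c(C[Zn]Cl)c1
F14 | step 14 | 2-(chloromethyl)-6-methylcyclohexa-2,5-diene-1,4-dione | CC1=CC(=O)C=C(CCl)C1=O
F15 | step 14 | 2-[(2E,6E,10E,14E)-16-[(tert-butyldimethylsilyl)oxy]-3,7,11,15-tetramethylhexadeca-2,6,10,14-tetraen-1-yl]-6-methylcyclohexa-2,5-diene-1,4-dione | C/C(=C\CC/C(C)=C/CC/C(C)=C/CC/C(C)=C/CC1=CC(=O)C=C(C)C1=O)CO[Si](C)(C)C(C)(C)C
A1 | alternative 1 | (3RS,4S,6E)-4-[(tert-butyldimethylsilyl)oxy]-8-(2,5-dimethoxy-3-methylphenyl)-2,6-dimethylocta-1,6-dien-3-ol (mixture of C6' epimers) | C=C(C)C(O)[C@@H](O[Si](C)(C)C(C)(C)C)C/C(C)=C/Cc1cc(OC)cc(C)c1OC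
A2 | alternative 1 | ethyl (4E,6S,8E)-6-[(tert-butyldimethylsilyl)oxy]-10-(2,5-dimethoxy-3-methylphenyl)-4,8-dimethyldeca-4,8-dienoate | CCOC(=O)CC/C(C)=C/[C@@H](O[Si](C)(C)C(C)(C)C)C/C(C)=C/Cc1cc(OC)cc(C)c1OC
A3 | alternative 2 | (2E,6E,10E)-12-[(tert-butyldimethylsilyl)oxy]-3,7,11-trimethyldodeca-2,6,10-trienal | C/C(=C\CC/C(C)=C/CC/C(C)=C/C=O)CO[Si](C)(C)C(C)(C)C
A4 | alternative 2 | (4S,5E,9E,13E)-4,15-bis[(tert-butyldimethylsilyl)oxy]-6,10,14-trimethylpentadeca-5,9,13-trien-1-yne | C/C(=C\CC/C(C)=C/CC/C(C)=C/[C@@H](O[Si](C)(C)C(C)(C)C)CC#C)CO[Si](C)(C)C(C)(C)C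
A5 | alternative 2 | 5',16'-bis(tert-butyldimethylsilyl) ether of the (5'S) target dimethyl ether | C/C(=C\CC/C(C)=C/CC/C(C)=C/[C@@H](O[Si](C)(C)C(C)(C)C)C/C(C)=C/Cc1cc(OC)cc(C)c1OC)CO[Si](C)(C)C(C)(C)C
A6 | alternative 3 | (2R)-1-(2,5-dimethoxy-3-methylphenyl)-3-methylbut-3-en-2-ol | C=C(C)[C@H](O)Cc1cc(OC)cc(C)c1OC
A7 | alternative 3 | (2R)-1-(2,5-dimethoxy-3-methylphenyl)-3-methylbut-3-en-2-yl (2E,6E,10E)-12-[(tert-butyldimethylsilyl)oxy]-3,7,11-trimethyldodeca-2,6,10-trien-1-yl ether | C=C(C)[C@@H](Cc1cc(OC)cc(C)c1OC)OC/C=C(\C)CC/C=C(\C)CC/C=C(\C)CO[Si](C)(C)C(C)(C)C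
A8 | alternative 3 | (2E,5S,6E,10E,14E)-16-[(tert-butyldimethylsilyl)oxy]-1-(2,5-dimethoxy-3-methylphenyl)-3,7,11,15-tetramethylhexadeca-2,6,10,14-tetraen-5-ol | C/C(=C\CC/C(C)=C/CC/C(C)=C/[C@@H](O)C/C(C)=C/Cc1cc(OC)cc(C)c1OC)CO[Si](C)(C)C(C)(C)C
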